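**Strategy**

Everything rests on cutting the two ether bonds at the aryl-bearing carbons, C2–O3 and C6–O7, of the 3,7-dioxabicyclo[3.3.0]octane. Both carbons are benzylic and para to an aryl oxygen, so one oxidation removes hydride from the two ArCH2 groups of a (2S,3S)-2,3-dibenzylbutane-1,4-diol, and each cation is trapped by the hydroxymethyl group of the other half. This closes both tetrahydrofuran rings (C1–C2–O3–C4–C5 and C5–C6–O7–C8–C1) and sets C2 and C6 in one operation. The precursor is that diol with one guaiacyl oxygen masked as an allyl ether and the other as a triisopropylsilyl ether, built by Evans alkylation and trans-selective lactone benzylation.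

Key step: step 10

**Remarks**

- Numbering of the bicycle: C1 and C5 are the ring-fusion carbons, C2 and C6 carry the aryl groups, O3 and O7 are the ring oxygens, C4 and C8 are the OCH2 carbons. The target is (1S,2R,5S,6R), with cis ring fusion and both aryl groups on the convex face. This maps onto a (2S,3S) diol and therefore onto the (4R)-oxazolidinone.
- Precursor design: no phenol is left free in the oxidation, because a free guaiacyl phenol would be re-oxidised by the quinone after its ring has closed. The oxygen that later carries the prenyl group is held as an allyl ether, since a prenyl ether would not survive the quinone. The diaryl core is C2-symmetric, so it does not matter which fragment supplies which aryl ring.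
- Assumption: 3-(4-hydroxy-3-methoxyphenyl)propanoic acid (dihydroferulic acid) is taken as a purchased starting material.

**Route**

Step 1
Reactants: 1 3-(4-hydroxy-3-methoxyphenyl)propanoic acid
Product: 3 3-[3-methoxy-4-(prop-2-enyloxy)phenyl]propanoic acid, via allyl ester 2 (not isolated)
Conditions: allyl bromide (2.5 equiv), K2CO3, DMF, 50 °C; then NaOH, MeOH/H2O, rt; HCl work-up
Reagents that add atoms: allyl bromide, C=CCBr; sodium hydroxide, [Na+].[OH-]
Why: Williamson O-alkylation of the phenoxide (the carboxylate is alkylated too) followed by saponification of the allyl ester should leave only the aryl allyl ether, which is inert to hydroxide.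

Step 2
Reactants: 3 3-[3-methoxy-4-(prop-2-enyloxy)phenyl]propanoic acid; 4 (4R)-4-benzyl-1,3-oxazolidin-2-one
Product: 6 (4R)-4-benzyl-3-{3-[3-methoxy-4-(prop-2-enyloxy)phenyl]propanoyl}-1,3-oxazolidin-2-one, via mixed pivalic anhydride 5 (not isolated)
Conditions: PivCl, Et3N, THF, −20 °C; then LiCl, 4, −20 °C → rt
Reagents that add atoms: none
Why: Mixed-anhydride N-acylation of the oxazolidinone, in which the hindered pivaloyl carbonyl directs the nitrogen to the arylpropanoyl carbonyl.

Step 3
Reactants: 6 (4R)-4-benzyl-3-{3-[3-methoxy-4-(prop-2-enyloxy)phenyl]propanoyl}-1,3-oxazolidin-2-one; 7 tert-butyl bromoacetate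
Product: 9 tert-butyl (3S)-4-[(4R)-4-benzyl-2-oxo-1,3-oxazolidin-3-yl]-3-{[3-methoxy-4-(prop-2-enyloxy)phenyl]methyl}-4-oxobutanoate, via sodium enolate 8 (not isolated)
Conditions: NaN(SiMe3)2, THF, −78 °C; then 7, −78 → −40 °C
Reagents that add atoms: none
Why: Evans asymmetric alkylation, in which the chelated (Z)-enolate is attacked by the reactive α-bromo ester on the face opposite the C4 benzyl group of the (4R)-auxiliary, setting the new stereocentre as S.

Step 4
Reactants: 9 tert-butyl (3S)-4-[(4R)-4-benzyl-2-oxo-1,3-oxazolidin-3-yl]-3-{[3-methoxy-4-(prop-2-enyloxy)phenyl]methyl}-4-oxobutanoate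
Product: 11 (4S)-4-{[3-methoxy-4-(prop-2-enyloxy)phenyl]methyl}oxolan-2-one, via hydroxy ester 10 (not isolated)
Conditions: LiBH4, H2O (1 equiv), Et2O, 0 °C; aqueous work-up; then TFA, CH2Cl2, 0 °C → rt
Reagents that add atoms: none
Why: Reductive cleavage of the imide (its exocyclic carbonyl is more electrophilic than the tert-butyl ester) followed by acid-mediated lactonisation with loss of isobutene; the stereocentre is not touched and becomes C4 (S) of the lactone.

Step 5
Reactants: 12 vanillin (4-hydroxy-3-methoxybenzaldehyde)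
Product: 13 3-methoxy-4-(triisopropylsilyloxy)benzaldehyde
Conditions: TIPSCl, imidazole, DMF, rt
Reagents that add atoms: triisopropylsilyl chloride, CC(C)[Si](Cl)(C(C)C)C(C)C
Why: Imidazole-promoted O-silylation of the phenol; the aldehyde does not react.

Step 6
Reactants: 13 3-methoxy-4-(triisopropylsilyloxy)benzaldehyde
Product: 14 [3-methoxy-4-(triisopropylsilyloxy)phenyl]methanol
Conditions: NaBH4, EtOH/THF, 0 °C
Reagents that add atoms: none
Why: Borohydride reduction of the aryl aldehyde to the benzylic alcohol, which the hindered aryl silyl ether tolerates in the cold.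

Step 7
Reactants: 14 [3-methoxy-4-(triisopropylsilyloxy)phenyl]methanol
Product: 15 [4-(bromomethyl)-2-methoxyphenoxy]triisopropylsilane
Conditions: PBr3 (0.4 equiv), Et2O, 0 °C; used without storage
Reagents that add atoms: phosphorus tribromide, BrP(Br)Br
Why: The primary benzylic alcohol is converted into the bromide through its phosphite ester and SN2 displacement by bromide, the usual access to p-silyloxybenzyl bromides.

Step 8
Reactants: 11 (4S)-4-{[3-methoxy-4-(prop-2-enyloxy)phenyl]methyl}oxolan-2-one; 15 [4-(bromomethyl)-2-methoxyphenoxy]triisopropylsilane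
Product: 17 (3S,4S)-4-{[3-methoxy-4-(prop-2-enyloxy)phenyl]methyl}-3-{[3-methoxy-4-(triisopropylsilyloxy)phenyl]methyl}oxolan-2-one, via lithium enolate 16 (not isolated)
Conditions: LiN(SiMe3)2, THF, −78 °C; then 15, DMPU, −78 → −20 °C
Reagents that add atoms: none
Why: Lactone enolate alkylation, in which the benzylic bromide approaches anti to the C4 benzyl substituent of the five-membered enolate and so sets C3 as S (trans lactone), as is established for β-benzyl-γ-butyrolactones.

Step 9
Reactants: 17 (3S,4S)-4-{[3-methoxy-4-(prop-2-enyloxy)phenyl]methyl}-3-{[3-methoxy-4-(triisopropylsilyloxy)phenyl]methyl}oxolan-2-one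
Product: 18 (2S,3S)-2-{[3-methoxy-4-(prop-2-enyloxy)phenyl]methyl}-3-{[3-methoxy-4-(triisopropylsilyloxy)phenyl]methyl}butane-1,4-diol
Conditions: LiAlH4, THF, 0 °C
Reagents that add atoms: none
Why: Hydride reduction of the lactone to the 1,4-diol touches no stereocentre, and the allyl ether and the hindered aryl silyl ether should be inert at 0 °C.

Step 10
Reactants: 18 (2S,3S)-2-{[3-methoxy-4-(prop-2-enyloxy)phenyl]methyl}-3-{[3-methoxy-4-(triisopropylsilyloxy)phenyl]methyl}butane-1,4-diol
Product: 20 (1S,2R,5S,6R)-2-[3-methoxy-4-(triisopropylsilyloxy)phenyl]-6-[3-methoxy-4-(prop-2-enyloxy)phenyl]-3,7-dioxabicyclo[3.3.0]octane, via hydroxymethyl tetrahydrofuran 19 (not isolated)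
Conditions: DDQ (2.2 equiv, two portions), 2,6-dichloropyridine, 4 Å MS, ClCH2CH2Cl, 0 °C → rt
Reagents that add atoms: none
Why: DDQ, as in the oxidative cleavage of p-methoxybenzyl ethers, takes hydride from the benzylic CH2 of each 3-methoxy-4-oxyphenyl ring, and the arene-stabilised cation is captured at once by the hydroxymethyl group on the distal backbone carbon; the closest known reaction type is the DDQ-mediated oxidative cycloetherification of aryl-substituted alkanols to 2-aryltetrahydrofurans, used here twice in one flask. Ring C5–C6–O7–C8–C1 should close first, at the more electron-rich allyloxyaryl side, by 5-exo-trig attack of O7 on cationic C6 to give 19, and ring C1–C2–O3–C4–C5 then closes in the same 5-exo-trig mode by attack of O3 on C2. C6 is controlled by the neighbouring C5 stereocentre, the aryl group taking the position trans to the C5 hydroxymethyl group in the envelope-like transition state. C2 is controlled by the ring already in place: C1 and C5 (both S and untouched) permit only a cis ring fusion, and O3 adds to the planar cation so that the aryl group lies on the convex face. The step needs O-capture in preference to Friedel–Crafts attack by the second arene and oxidation of the remaining CH2 in preference to the benzylic ether C–H just formed; the tethered primary hydroxyl closing a five-membered ring in a buffered, acid-free medium secures the first, and the absence of any free phenol, the limited charge of oxidant and the poorer alignment of the ring C–H with its arene secure the second.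

Step 11
Reactants: 20 (1S,2R,5S,6R)-2-[3-methoxy-4-(triisopropylsilyloxy)phenyl]-6-[3-methoxy-4-(prop-2-enyloxy)phenyl]-3,7-dioxabicyclo[3.3.0]octane
Product: 21 2-methoxy-4-{(1S,2R,5S,6R)-6-[3-methoxy-4-(triisopropylsilyloxy)phenyl]-3,7-dioxabicyclo[3.3.0]octan-2-yl}phenol
Conditions: Pd(PPh3)4 (5 mol %), morpholine, THF, rt
Reagents that add atoms: none
Why: Palladium-catalysed deallylation (Tsuji–Trost ionisation of the aryl allyl ether and transfer of the allyl group to morpholine) should free the phenol under neutral conditions that leave the silyl ether and both benzylic ethers intact.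

Step 12
Reactants: 21 2-methoxy-4-{(1S,2R,5S,6R)-6-[3-methoxy-4-(triisopropylsilyloxy)phenyl]-3,7-dioxabicyclo[3.3.0]octan-2-yl}phenol
Product: 22 (1S,2R,5S,6R)-2-[3-methoxy-4-(triisopropylsilyloxy)phenyl]-6-{3-methoxy-4-[(3-methylbut-2-enyl)oxy]phenyl}-3,7-dioxabicyclo[3.3.0]octane
Conditions: prenyl bromide, K2CO3, acetone, rt → 40 °C
Reagents that add atoms: prenyl bromide (1-bromo-3-methylbut-2-ene), CC(C)=CCBr
Why: Williamson etherification of the only free phenol with a reactive allylic bromide (SN2) in an aprotic medium that the aryl silyl ether should tolerate.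

Step 13
Reactants: 22 (1S,2R,5S,6R)-2-[3-methoxy-4-(triisopropylsilyloxy)phenyl]-6-{3-methoxy-4-[(3-methylbut-2-enyl)oxy]phenyl}-3,7-dioxabicyclo[3.3.0]octane
Product: 23 2-methoxy-4-[(1S,2R,5S,6R)-6-{3-methoxy-4-[(3-methylbut-2-enyl)oxy]phenyl}-3,7-dioxabicyclo[3.3.0]octan-2-yl]phenol (CNP0185952.2)
Conditions: Bu4NF, THF, 0 °C; aqueous NH4Cl
Reagents that add atoms: none
Why: Fluoride-induced cleavage of the aryl silyl ether, driven by the Si–F bond, to which the prenyl ether and the benzylic ethers are inert.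

**Compound list**

1 | 3-(4-hydroxy-3-methoxyphenyl)propanoic acid (dihydroferulic acid) | COc1cc(CCC(=O)O)ccc1O | starting material
2 | prop-2-enyl 3-[3-methoxy-4-(prop-2-enyloxy)phenyl]propanoate | C=CCOC(=O)CCc1ccc(OCC=C)c(OC)c1 | intermediate
3 | 3-[3-methoxy-4-(prop-2-enyloxy)phenyl]propanoic acid | OC(=O)CCc1ccc(OCC=C)c(OC)c1 | intermediate
4 | (4R)-4-benzyl-1,3-oxazolidin-2-one | O=C1N[C@H](Cc2ccccc2)CO1 | starting material
5 | 2,2-dimethylpropanoic 3-[3-methoxy-4-(prop-2-enyloxy)phenyl]propanoic anhydride | CC(C)(C)C(=O)OC(=O)CCc1ccc(OCC=C)c(OC)c1 | intermediate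
6 | (4R)-4-benzyl-3-{3-[3-methoxy-4-(prop-2-enyloxy)phenyl]propanoyl}-1,3-oxazolidin-2-one | O=C(CCc1ccc(OCC=C)c(OC)c1)N1[C@H](Cc2ccccc2)COC1=O | intermediate
7 | tert-butyl bromoacetate | CC(C)(C)OC(=O)CBr | starting material
8 | sodium (Z)-enolate of 6 | [Na+].[O-]/C(=C\Cc1ccc(OCC=C)c(OC)c1)N1[C@H](Cc2ccccc2)COC1=O | intermediate
9 | tert-butyl (3S)-4-[(4R)-4-benzyl-2-oxo-1,3-oxazolidin-3-yl]-3-{[3-methoxy-4-(prop-2-enyloxy)phenyl]methyl}-4-oxobutanoate | C=CCOc1ccc(C[C@@H](CC(=O)OC(C)(C)C)C(=O)N2[C@H](Cc3ccccc3)COC2=O)cc1OC | intermediate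
10 | tert-butyl (3S)-3-(hydroxymethyl)-4-[3-methoxy-4-(prop-2-enyloxy)phenyl]butanoate | C=CCOc1ccc(C[C@@H](CC(=O)OC(C)(C)C)CO)cc1OC | intermediate
11 | (4S)-4-{[3-methoxy-4-(prop-2-enyloxy)phenyl]methyl}oxolan-2-one | O=C1C[C@H](Cc2ccc(OCC=C)c(OC)c2)CO1 | intermediate
12 | vanillin (4-hydroxy-3-methoxybenzaldehyde) | COc1cc(C=O)ccc1O | starting material
13 | 3-methoxy-4-(triisopropylsilyloxy)benzaldehyde | COc1cc(C=O)ccc1O[Si](C(C)C)(C(C)C)C(C)C | intermediate
14 | [3-methoxy-4-(triisopropylsilyloxy)phenyl]methanol | COc1cc(CO)ccc1O[Si](C(C)C)(C(C)C)C(C)C | intermediate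
15 | [4-(bromomethyl)-2-methoxyphenoxy]triisopropylsilane | COc1cc(CBr)ccc1O[Si](C(C)C)(C(C)C)C(C)C | intermediate
16 | lithium enolate of 11 | [Li+].[O-]C1=C[C@H](Cc2ccc(OCC=C)c(OC)c2)CO1 | intermediate
17 | (3S,4S)-4-{[3-methoxy-4-(prop-2-enyloxy)phenyl]methyl}-3-{[3-methoxy-4-(triisopropylsilyloxy)phenyl]methyl}oxolan-2-one (trans) | O=C1OC[C@@H](Cc2ccc(OCC=C)c(OC)c2)[C@@H]1Cc3ccc(O[Si](C(C)C)(C(C)C)C(C)C)c(OC)c3 | intermediate
18 | (2S,3S)-2-{[3-methoxy-4-(prop-2-enyloxy)phenyl]methyl}-3-{[3-methoxy-4-(triisopropylsilyloxy)phenyl]methyl}butane-1,4-diol | C=CCOc1ccc(C[C@H](CO)[C@@H](CO)Cc2ccc(O[Si](C(C)C)(C(C)C)C(C)C)c(OC)c2)cc1OC | intermediate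
19 | [(2R,3S,4S)-2-[3-methoxy-4-(prop-2-enyloxy)phenyl]-4-{[3-methoxy-4-(triisopropylsilyloxy)phenyl]methyl}oxolan-3-yl]methanol | COc1cc(C[C@@H]2CO[C@@H](c3ccc(OCC=C)c(OC)c3)[C@@H]2CO)ccc1O[Si](C(C)C)(C(C)C)C(C)C | intermediate
20 | (1S,2R,5S,6R)-2-[3-methoxy-4-(triisopropylsilyloxy)phenyl]-6-[3-methoxy-4-(prop-2-enyloxy)phenyl]-3,7-dioxabicyclo[3.3.0]octane | COc1cc([C@@H]2OC[C@@H]3[C@H]2CO[C@H]3c2ccc(OCC=C)c(OC)c2)ccc1O[Si](C(C)C)(C(C)C)C(C)C | intermediate
21 | 2-methoxy-4-{(1S,2R,5S,6R)-6-[3-methoxy-4-(triisopropylsilyloxy)phenyl]-3,7-dioxabicyclo[3.3.0]octan-2-yl}phenol | COc1cc([C@@H]2OC[C@@H]3[C@H]2CO[C@H]3c2ccc(O)c(OC)c2)ccc1O[Si](C(C)C)(C(C)C)C(C)C | intermediate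
22 | (1S,2R,5S,6R)-2-[3-methoxy-4-(triisopropylsilyloxy)phenyl]-6-{3-methoxy-4-[(3-methylbut-2-enyl)oxy]phenyl}-3,7-dioxabicyclo[3.3.0]octane | COc1cc([C@@H]2OC[C@@H]3[C@H]2CO[C@H]3c2ccc(OCC=C(C)C)c(OC)c2)ccc1O[Si](C(C)C)(C(C)C)C(C)C | intermediate
23 | 2-methoxy-4-[(1S,2R,5S,6R)-6-{3-methoxy-4-[(3-methylbut-2-enyl)oxy]phenyl}-3,7-dioxabicyclo[3.3.0]octan-2-yl]phenol (CNP0185952.2) | COc1cc([C@@H]2OC[C@@H]3[C@H]2CO[C@H]3c2ccc(OCC=C(C)C)c(OC)c2)ccc1O | target

**Step count**

Total step count: 13.
Longest linear sequence: 10 steps (steps 1–4 and 8–13, from acid 1).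

**Steps most likely to fail**

1. Step 10. The oxidation may run past the ether stage by taking hydride from a benzylic ether C–H that has already formed. A benzylic cation may also be captured by the neighbouring arene instead of the hydroxyl, or acid released by the spent oxidant may reopen a ring and erode the configuration at C2 or C6. The fallback brings in one benzylic oxygen by carbonyl chemistry, so that a single C–H oxidation remains, and sets out from lactone 11 and aldehyde 13. The lithium enolate 16 is added to 13 (THF, −78 °C) to give the trans aldol adduct F1 as a mixture of carbinol epimers, both of which are usable. LiAlH4 (THF, 0 °C) reduces it to the triol F2. A catalytic amount of camphorsulfonic acid (CH2Cl2, 0 °C) ionises the benzylic carbinol, and the distal hydroxymethyl group closes the first ring to give the tetrahydrofuran F3, with the aryl group trans to the hydroxymethyl group. One equivalent of DDQ under the buffered conditions of step 10 then oxidises the only remaining benzylic CH2, that of the more electron-rich allyloxy ring, and the route is rejoined at 20.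

2. Step 8. The electron-rich benzylic bromide may ionise and condense with itself before it alkylates the enolate, or a second alkylation and incomplete anti selectivity may lower the return. The fallback forms the same C–C bond by aldol addition and removes the carbinol oxygen afterwards; it sets out from lactone 11 and aldehyde 13. The aldol adduct F1 is converted with MsCl and Et3N into the mesylate F4, which DBU eliminates to the (E)-arylidene lactone F5. Conjugate reduction with Stryker's reagent [(Ph3P)CuH]6 should give the saturated lactone, in part as the cis lactone F6, and equilibration of the α-centre with DBU should move the material to the more stable trans isomer. The route is rejoined at 17.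

3. Step 4. Hydride may attack the ring carbonyl of the auxiliary or the tert-butyl ester in competition with the exocyclic imide carbonyl. The fallback removes the auxiliary by hydrolysis and reduces the free acid selectively; it sets out from 9. LiOH/H2O2 (THF/H2O, 0 °C) should give the acid F7 and the recovered auxiliary. Isobutyl chloroformate and N-methylmorpholine (THF, −15 °C) convert the acid into the mixed carbonic anhydride F8, which NaBH4 reduces to the hydroxy ester. The route is rejoined at 10, which is lactonised to 11 as in step 4.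

**Further compounds**

F1 | step 10 | (3R,4S)-3-{hydroxy[3-methoxy-4-(triisopropylsilyloxy)phenyl]methyl}-4-{[3-methoxy-4-(prop-2-enyloxy)phenyl]methyl}oxolan-2-one (both carbinol epimers) | O=C1OC[C@@H](Cc2ccc(OCC=C)c(OC)c2)[C@@H]1C(O)c3ccc(O[Si](C(C)C)(C(C)C)C(C)C)c(OC)c3
F2 | step 10 | (2S,3S)-2-{hydroxy[3-methoxy-4-(triisopropylsilyloxy)phenyl]methyl}-3-{[3-methoxy-4-(prop-2-enyloxy)phenyl]methyl}butane-1,4-diol (both carbinol epimers) | C=CCOc1ccc(C[C@H](CO)[C@@H](CO)C(O)c2ccc(O[Si](C(C)C)(C(C)C)C(C)C)c(OC)c2)cc1OC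
F3 | step 10 | [(2R,3S,4S)-2-[3-methoxy-4-(triisopropylsilyloxy)phenyl]-4-{[3-methoxy-4-(prop-2-enyloxy)phenyl]methyl}oxolan-3-yl]methanol | COc1cc([C@@H]2OC[C@@H](Cc3ccc(OCC=C)c(OC)c3)[C@H]2CO)ccc1O[Si](C(C)C)(C(C)C)C(C)C
F4 | step 8 | [3-methoxy-4-(triisopropylsilyloxy)phenyl][(3R,4S)-4-{[3-methoxy-4-(prop-2-enyloxy)phenyl]methyl}-2-oxooxolan-3-yl]methyl methanesulfonate (both epimers at the sulfonate carbon) | O=C1OC[C@@H](Cc2ccc(OCC=C)c(OC)c2)[C@@H]1C(OS(C)(=O)=O)c3ccc(O[Si](C(C)C)(C(C)C)C(C)C)c(OC)c3
F5 | step 8 | (3E,4S)-3-{[3-methoxy-4-(triisopropylsilyloxy)phenyl]methylidene}-4-{[3-methoxy-4-(prop-2-enyloxy)phenyl]methyl}oxolan-2-one | O=C1OC[C@@H](Cc2ccc(OCC=C)c(OC)c2)/C1=C\c3ccc(O[Si](C(C)C)(C(C)C)C(C)C)c(OC)c3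
F6 | step 8 | (3R,4S)-4-{[3-methoxy-4-(prop-2-enyloxy)phenyl]methyl}-3-{[3-methoxy-4-(triisopropylsilyloxy)phenyl]methyl}oxolan-2-one (cis epimer of 17) | O=C1OC[C@@H](Cc2ccc(OCC=C)c(OC)c2)[C@H]1Cc3ccc(O[Si](C(C)C)(C(C)C)C(C)C)c(OC)c3
F7 | step 4 | (2S)-4-tert-butoxy-2-{[3-methoxy-4-(prop-2-enyloxy)phenyl]methyl}-4-oxobutanoic acid | C=CCOc1ccc(C[C@@H](CC(=O)OC(C)(C)C)C(=O)O)cc1OC
F8 | step 4 | (2S)-4-tert-butoxy-2-{[3-methoxy-4-(prop-2-enyloxy)phenyl]methyl}-4-oxobutanoic 2-methylpropyl carbonic anhydride | C=CCOc1ccc(C[C@@H](CC(=O)OC(C)(C)C)C(=O)OC(=O)OCC(C)C)cc1OC
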